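Read the order in coupling partner as a stretch above 1, with 1 as the zero of the scale.

| setting | amber | flask |
|---|---|---|
| left-handed substrate | 1.2 M | 1.2 M |
| right-handed substrate | 1.2 M | 1.2 M |
| coupling partner | 0.96 M | 0.960 M |
| free catalyst | 24 mM | 24 mM |
| remark | the very flask that is asked about, followed so far |  |

- amber (time / h: left-handed product / %): 4.00: 12.1; 10.0: 18.3; 20.0: 22.4; 30.0: 24.1

(readings scatter by 0.3 percentage points)

* apparent order in free catalyst when 5.0% of the left-handed substrate and right-handed substrate together are converted (percent change of the rate of making left-handed product for one percent more free catalyst charged)
* apparent order in coupling partner when 5.0% of the left-handed substrate and right-handed substrate together are converted (percent change of the rate of making left-handed product for one percent more coupling partner charged)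

1. At a fixed conversion I took the coupling partner spent in this flask as a fixed amount, 0.120 M, one for each substrate converted, whichever hand takes it. So extra charge lands whole on what stands at the look. One percent more charge is then 1.14 percent more standing coupling partner; this charge over what stands is the stretch.

2. One number was not enough: the amber run, this same flask, fades. I integrated the rate per left-handed substrate and coupling partner. The reading was 0.0866 L mol⁻¹ h⁻¹ up to 4.00 h, but 0.0295 L mol⁻¹ h⁻¹ from 10.0 h to 20.0 h.

3. I guessed that the reciprocal of this activity climbs straight in time, as when free catalyst meets free catalyst; no run tests this. The logarithmic catalyst loss at the look is then that slope times the integral needed to reach the look, 0.117 L mol⁻¹, which gives 0.201.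

4. Taking that integral to shrink in proportion to the coupling partner charge, I added this to the stretch and committed to 1.34 in coupling partner. At the fixed conversion the same guess leaves the surviving share unchanged by the catalyst charge, so I took 1 in free catalyst.

5. The forecast gave 1.05 in free catalyst and 0.95 in coupling partner, noting that “no run varied either charge”.

The flask gave 1.0 in free catalyst and 1.3 in coupling partner, with the look at 1.16 h.

    coupling partner + free catalyst + left-handed substrate → free catalyst + left-handed product (k = 4.60 L² mol⁻² h⁻¹)
    coupling partner + free catalyst + right-handed substrate → free catalyst + right-handed product (k = 0.0390 L² mol⁻² h⁻¹)
    coupling partner + free catalyst → spent catalyst A (k = 0.00420 L mol⁻¹ h⁻¹)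
    2 free catalyst → spent catalyst B (k = 3.70 L mol⁻¹ h⁻¹)

At the start the left-handed step used coupling partner 120 times as fast as the right-handed step. Taking the stretch off the order leaves 0.160, and the logarithm of one plus twice the constant of the step to spent catalyst B times the catalyst charge times the time of the look is 0.187.

Readings and results stem from a simulated flask on assumed constants; noise was put on by code.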